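**Retrosynthetic overview** (isoflavone numbering: ring A C5–C8, pyranone C2–C4, ring B C1'–C6')
1. The 7-O-allyl group comes off last. Before that, the furan ring is closed by forming C3–C1' and C2–O–C2' in one Nenitzescu-type union of a ring-A 2-(pyrrolidin-1-yl)chromone with 2,2-dimethyl-2H-chromene-5,8-dione (ring B with its pyran).
2. The quinone comes from 5,8-dimethoxy-2,2-dimethyl-2H-chromene. Its pyran ring is built in the key step from 3,6-dimethoxybenzyne and 3-methylbut-2-enal: aryl C3'–CH= and aryl C4'–O by [2+2] addition of the aldehyde C=O to the aryne, then 4π ring opening and oxa-6π closure (O–CMe2).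
3. Enabling feature: ring B is a hydroquinone (oxygens on C2' and C5', para), and the pyran is fused on the C3'–C4' bond lying between these two oxygen-bearing carbons. C3' and C4' are therefore the two equivalent carbons of a C2-symmetric 3,6-dioxygenated aryne, so no regiochemical question arises; the pyran oxygen set in this step later polarizes the quinone and directs the union.
4. The ring-A partner comes from 2,4,6-trihydroxyacetophenone: double C-prenylation, 4-O-allylation, pyranone ring through CS2 (thione, then S-methylation), acid closure of the C6 prenyl group onto 5-OH, then SMe/pyrrolidine exchange.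
5. Ring order: ring-B pyran (key step), then quinone; pyranone, then ring-A dihydropyran; furan ring last.

Key step: step 4

Remark: the target has no stereocentre, so no configuration has to be set; 1, 9, 15 and 16 are taken as commercial.

**Step 1**
Reactants: 1 2,5-dimethoxyphenol
Product: 2 2,5-dimethoxyphenyl propan-2-ylcarbamate
Conditions: iPrNCO, Et3N (cat.), CH2Cl2, rt
Reagents that add atoms: isopropyl isocyanate CC(C)N=C=O
Why: Base-catalysed addition of the phenol to the isocyanate (carbamoylation) installs an ortho-directing group that can later be removed under mild non-reductive conditions.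

**Step 2**
Reactants: 2 2,5-dimethoxyphenyl propan-2-ylcarbamate
Product: 6 3,6-dimethoxy-2-(trimethylsilyl)phenyl propan-2-ylcarbamate, via N-silyl carbamate 3 (not isolated), via aryllithium 4 (not isolated), via N-silyl C-silyl carbamate 5 (not isolated)
Conditions: TBSOTf, TMEDA, Et2O, 0 °C to rt; then TMEDA, n-BuLi, −78 °C; TMSCl, −78 °C to rt; aq NaHSO4 work-up
Reagents that add atoms: chlorotrimethylsilane C[Si](C)(C)Cl; tert-butyldimethylsilyl trifluoromethanesulfonate CC(C)(C)[Si](C)(C)OS(=O)(=O)C(F)(F)F (its silyl group stays only in 3, 4 and 5)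
Why: Directed ortho-metalation: after in situ N-silylation the carbamate directs lithiation to C6, the only position flanked by both the carbamate and a methoxy group, TMSCl traps the aryllithium and the N–Si bond is hydrolysed on work-up.

**Step 3**
Reactants: 6 3,6-dimethoxy-2-(trimethylsilyl)phenyl propan-2-ylcarbamate
Product: 8 3,6-dimethoxy-2-(trimethylsilyl)phenyl trifluoromethanesulfonate, via silyl phenol 7 (not isolated)
Conditions: DBU, Et2NH, MeCN, 40 °C; then PhNTf2, rt
Reagents that add atoms: N-phenylbis(trifluoromethanesulfonimide) O=S(=O)(N(c1ccccc1)S(=O)(=O)C(F)(F)F)C(F)(F)F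
Why: DBU-promoted E1cB loss of isopropyl isocyanate (trapped by Et2NH as a urea) frees the phenoxide, which is O-sulfonylated in the same flask by PhNTf2 (carbamate cleavage and triflation).

**Step 4**
Reactants: 8 3,6-dimethoxy-2-(trimethylsilyl)phenyl trifluoromethanesulfonate, 9 3-methylbut-2-enal
Product: 13 5,8-dimethoxy-2,2-dimethyl-2H-chromene, via aryne 10 (not isolated), via benzoxete 11 (not isolated), via o-quinone methide 12 (not isolated)
Conditions: CsF (3 equiv), 9 (5 equiv), MeCN, rt, slow addition of 8
Reagents that add atoms: none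
Why: Fluoride attacks silicon of 8 and triflate leaves to give the C2-symmetric aryne 10; the carbonyl oxygen of 9 adds to one aryne carbon and the aryl anion closes on the carbonyl carbon (formal [2+2]) to benzoxete 11, which opens by 4π-electrocyclic cleavage of its O–CH bond to o-quinone methide 12, and 12 closes by oxa-6π-electrocyclization onto the CMe2 terminus to give the 2H-pyran of 13. The closest known reaction type is the insertion of arynes into the C=O bond of α,β-unsaturated aldehydes (and of formamides), which gives 2H-chromenes through o-quinone methides. Ring closure modes: the transient four-membered oxete by stepwise [2+2] (attack of the aryl anion on the oxocarbenium carbon), the six-membered pyran by thermal disrotatory 6π-electrocyclization of the Z-configured dienone. No stereocentre is formed: C2 of the pyran carries two methyl groups, the stereocentre of 11 is lost on ring opening, and only the Z isomer of 12 can close while the E isomer should equilibrate through its zwitterionic form. The step needs regioselectivity and chemoselectivity: the first is removed by the symmetry of 10 (both aryne carbons are equivalent, each flanked by OMe), the second (C=O addition over ene reaction with the methyl groups or [4+2] addition across the enal) should be secured by the polarized, unhindered aldehyde oxygen, used in excess while the aryne is released slowly.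

**Step 5**
Reactants: 13 5,8-dimethoxy-2,2-dimethyl-2H-chromene
Product: 14 2,2-dimethyl-2H-chromene-5,8-dione
Conditions: (NH4)2Ce(NO3)6 (2.5 equiv), MeCN/H2O 2:1, 0 °C
Reagents that add atoms: water O
Why: Oxidative demethylation of a 1,4-dimethoxyarene by tetravalent cerium gives the p-quinone at 0 °C faster than the styrene-type alkene should react, the quinone oxygens coming from water.

**Step 6**
Reactants: 15 1-(2,4,6-trihydroxyphenyl)ethan-1-one, 16 1-bromo-3-methylbut-2-ene
Product: 17 1-[2,4,6-trihydroxy-3,5-bis(3-methylbut-2-en-1-yl)phenyl]ethan-1-one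
Conditions: 16 (2.1 equiv), 10% aq KOH, 0 °C to rt
Reagents that add atoms: none
Why: The phloroglucinol-type phenoxide is C-alkylated at both free ring positions by the allylic bromide in aqueous base (C-prenylation of a phloroglucinol anion), a known route to this ketone that should need chromatographic removal of mono- and gem-dialkylated by-products.

**Step 7**
Reactants: 17 1-[2,4,6-trihydroxy-3,5-bis(3-methylbut-2-en-1-yl)phenyl]ethan-1-one
Product: 18 1-[2,6-dihydroxy-3,5-bis(3-methylbut-2-en-1-yl)-4-(prop-2-en-1-yloxy)phenyl]ethan-1-one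
Conditions: allyl bromide (1.05 equiv), K2CO3 (1.1 equiv), acetone, rt
Reagents that add atoms: allyl bromide C=CCBr
Why: The 4-OH, para to the acetyl group and not hydrogen-bonded to it, is the most acidic hydroxyl and should be alkylated selectively by one equivalent of allyl bromide (Williamson ether synthesis).

**Step 8**
Reactants: 18 1-[2,6-dihydroxy-3,5-bis(3-methylbut-2-en-1-yl)-4-(prop-2-en-1-yloxy)phenyl]ethan-1-one
Product: 20 4,5-dihydroxy-6,8-bis(3-methylbut-2-en-1-yl)-7-(prop-2-en-1-yloxy)-2H-chromene-2-thione, via β-oxodithioacid 19 (not isolated)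
Conditions: KOtBu (4.5 equiv), CS2 (1.5 equiv), THF, 0 °C to rt; then 1 M HCl
Reagents that add atoms: carbon disulfide S=C=S
Why: The ketone enolate adds to CS2 (Claisen-type thioacylation) and on acidification the β-oxodithioacid cyclizes onto one of the two equivalent ortho hydroxyls with loss of H2S, the standard route from 2-hydroxyacetophenones to 4-hydroxy-2H-chromene-2-thiones.

**Step 9**
Reactants: 20 4,5-dihydroxy-6,8-bis(3-methylbut-2-en-1-yl)-7-(prop-2-en-1-yloxy)-2H-chromene-2-thione
Product: 21 5-hydroxy-6,8-bis(3-methylbut-2-en-1-yl)-2-(methylsulfanyl)-7-(prop-2-en-1-yloxy)-4H-chromen-4-one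
Conditions: MeI (1.05 equiv), K2CO3, acetone, 0 °C to rt
Reagents that add atoms: iodomethane CI
Why: The soft thiolate sulfur of the 2-sulfanylchromone tautomer should be methylated much faster than the carbonyl-chelated 5-OH (S-alkylation).

**Step 10**
Reactants: 21 5-hydroxy-6,8-bis(3-methylbut-2-en-1-yl)-2-(methylsulfanyl)-7-(prop-2-en-1-yloxy)-4H-chromen-4-one
Product: 22 2,2-dimethyl-6-(3-methylbut-2-en-1-yl)-8-(methylsulfanyl)-5-(prop-2-en-1-yloxy)-3,4-dihydro-2H,10H-pyrano[2,3-f]chromen-10-one
Conditions: p-TsOH·H2O (0.2 equiv), toluene, 60 °C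
Reagents that add atoms: none
Why: Acid protonates the prenyl alkenes reversibly and only the C6 tertiary cation has a free neighbouring hydroxyl (5-OH), so Markovnikov 6-endo hydroalkoxylation closes the 2,2-dimethyldihydropyran there, while the C8 prenyl group, flanked by the allyl ether and the ring oxygen, should return unchanged.

**Step 11**
Reactants: 22 2,2-dimethyl-6-(3-methylbut-2-en-1-yl)-8-(methylsulfanyl)-5-(prop-2-en-1-yloxy)-3,4-dihydro-2H,10H-pyrano[2,3-f]chromen-10-one
Product: 23 2,2-dimethyl-6-(3-methylbut-2-en-1-yl)-5-(prop-2-en-1-yloxy)-8-(pyrrolidin-1-yl)-3,4-dihydro-2H,10H-pyrano[2,3-f]chromen-10-one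
Conditions: pyrrolidine (10 equiv), 1,4-dioxane, 80 °C
Reagents that add atoms: pyrrolidine C1CCNC1
Why: Addition–elimination (nucleophilic vinylic substitution) of the amine at C2 of the 2-(methylsulfanyl)chromone, a vinylogous thioester, expels methanethiol, as in the preparation of 2-morpholinochromones.

**Step 12**
Reactants: 23 2,2-dimethyl-6-(3-methylbut-2-en-1-yl)-5-(prop-2-en-1-yloxy)-8-(pyrrolidin-1-yl)-3,4-dihydro-2H,10H-pyrano[2,3-f]chromen-10-one, 14 2,2-dimethyl-2H-chromene-5,8-dione
Product: 25 7-O-allyl ether of the target, via hydroquinone adduct 24 (not isolated)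
Conditions: AcOH, N2, rt then 60 °C
Reagents that add atoms: none
Why: Nenitzescu-type benzofuran annulation: the enaminone carbon of 23 (C3 in isoflavone numbering) adds in Michael fashion to C6 of 14, the position β to the more electrophilic C8 carbonyl (the C5 carbonyl is a vinylogous ester of the pyran oxygen), then the C5-OH of hydroquinone 24 attacks the protonated aminochromone at C2 in a 5-exo closure and pyrrolidine is lost, the same course as the known reaction of tertiary enaminones and ketene N,O-acetals with p-quinones to 5-hydroxybenzofurans.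

**Step 13**
Reactants: 25 7-O-allyl ether of the target
Product: 26 CNP0081330.0
Conditions: Pd(PPh3)4 (5 mol %), morpholine (5 equiv), THF, rt
Reagents that add atoms: none
Why: Zerovalent palladium ionizes the allyl aryl ether to a π-allyl complex that morpholine captures (Tsuji–Trost deallylation), neutral conditions that should leave the prenyl group, the chromene and the phenols untouched.

**Compound list**
1 | 2,5-dimethoxyphenol | COc1ccc(OC)c(O)c1 | starting material
2 | 2,5-dimethoxyphenyl propan-2-ylcarbamate | COc1ccc(OC)c(OC(=O)NC(C)C)c1 | intermediate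
3 | 2,5-dimethoxyphenyl N-(tert-butyldimethylsilyl)-N-(propan-2-yl)carbamate | COc1ccc(OC)c(OC(=O)N(C(C)C)[Si](C)(C)C(C)(C)C)c1 | intermediate (not isolated)
4 | 6-lithio derivative of 3 | COc1ccc(OC)c(OC(=O)N(C(C)C)[Si](C)(C)C(C)(C)C)c1[Li] | intermediate (not isolated)
5 | 3,6-dimethoxy-2-(trimethylsilyl)phenyl N-(tert-butyldimethylsilyl)-N-(propan-2-yl)carbamate | COc1ccc(OC)c(OC(=O)N(C(C)C)[Si](C)(C)C(C)(C)C)c1[Si](C)(C)C | intermediate (not isolated)
6 | 3,6-dimethoxy-2-(trimethylsilyl)phenyl propan-2-ylcarbamate | COc1ccc(OC)c([Si](C)(C)C)c1OC(=O)NC(C)C | intermediate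
7 | 3,6-dimethoxy-2-(trimethylsilyl)phenol (formed as its DBU salt) | COc1ccc(OC)c([Si](C)(C)C)c1O | intermediate (not isolated)
8 | 3,6-dimethoxy-2-(trimethylsilyl)phenyl trifluoromethanesulfonate | COc1ccc(OC)c([Si](C)(C)C)c1OS(=O)(=O)C(F)(F)F | intermediate
9 | 3-methylbut-2-enal | CC(C)=CC=O | starting material
10 | 3,6-dimethoxybenzyne (1,2-didehydro-3,6-dimethoxybenzene) | COC1=CC=C(OC)C#C1 | intermediate (not isolated)
11 | 3,6-dimethoxy-2-(2-methylprop-1-en-1-yl)-2H-benzo[b]oxete (racemic) | COc1ccc(OC)c2c1OC2C=C(C)C | intermediate (not isolated)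
12 | (6Z)-2,5-dimethoxy-6-(3-methylbut-2-en-1-ylidene)cyclohexa-2,4-dien-1-one | COC1=CC=C(OC)/C(=C/C=C(C)C)C1=O | intermediate (not isolated)
13 | 5,8-dimethoxy-2,2-dimethyl-2H-chromene | COc1ccc(OC)c2OC(C)(C)C=Cc12 | intermediate
14 | 2,2-dimethyl-2H-chromene-5,8-dione | O=C1C=CC(=O)C2=C1C=CC(C)(C)O2 | intermediate
15 | 1-(2,4,6-trihydroxyphenyl)ethan-1-one | CC(=O)c1c(O)cc(O)cc1O | starting material
16 | 1-bromo-3-methylbut-2-ene (prenyl bromide) | CC(C)=CCBr | starting material
17 | 1-[2,4,6-trihydroxy-3,5-bis(3-methylbut-2-en-1-yl)phenyl]ethan-1-one | CC(=O)c1c(O)c(CC=C(C)C)c(O)c(CC=C(C)C)c1O | intermediate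
18 | 1-[2,6-dihydroxy-3,5-bis(3-methylbut-2-en-1-yl)-4-(prop-2-en-1-yloxy)phenyl]ethan-1-one | CC(=O)c1c(O)c(CC=C(C)C)c(OCC=C)c(CC=C(C)C)c1O | intermediate
19 | 3-[2,6-dihydroxy-3,5-bis(3-methylbut-2-en-1-yl)-4-(prop-2-en-1-yloxy)phenyl]-3-oxopropanedithioic acid (formed as its potassium salt) | SC(=S)CC(=O)c1c(O)c(CC=C(C)C)c(OCC=C)c(CC=C(C)C)c1O | intermediate (not isolated)
20 | 4,5-dihydroxy-6,8-bis(3-methylbut-2-en-1-yl)-7-(prop-2-en-1-yloxy)-2H-chromene-2-thione | S=c1cc(O)c2c(O)c(CC=C(C)C)c(OCC=C)c(CC=C(C)C)c2o1 | intermediate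
21 | 5-hydroxy-6,8-bis(3-methylbut-2-en-1-yl)-2-(methylsulfanyl)-7-(prop-2-en-1-yloxy)-4H-chromen-4-one | CSc1cc(=O)c2c(O)c(CC=C(C)C)c(OCC=C)c(CC=C(C)C)c2o1 | intermediate
22 | 2,2-dimethyl-6-(3-methylbut-2-en-1-yl)-8-(methylsulfanyl)-5-(prop-2-en-1-yloxy)-3,4-dihydro-2H,10H-pyrano[2,3-f]chromen-10-one (isoflavone numbering: SMe on C2, O-allyl on C7, prenyl on C8, dihydropyran oxygen on C5) | CSc1cc(=O)c2c3OC(C)(C)CCc3c(OCC=C)c(CC=C(C)C)c2o1 | intermediate
23 | 2,2-dimethyl-6-(3-methylbut-2-en-1-yl)-5-(prop-2-en-1-yloxy)-8-(pyrrolidin-1-yl)-3,4-dihydro-2H,10H-pyrano[2,3-f]chromen-10-one | O=c1cc(N2CCCC2)oc2c(CC=C(C)C)c(OCC=C)c3CCC(C)(C)Oc3c12 | intermediate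
24 | 9-(5,8-dihydroxy-2,2-dimethyl-2H-chromen-6-yl) derivative of 23 | O=c1c(-c4cc(O)c5OC(C)(C)C=Cc5c4O)c(N4CCCC4)oc2c(CC=C(C)C)c(OCC=C)c3CCC(C)(C)Oc3c12 | intermediate (not isolated)
25 | 7-O-allyl ether of the target: benzofuro[2,3-b]chromen-4-one core with a 2,2-dimethyldihydropyran fused at C5–C6 (O on C5), O-allyl on C7, prenyl on C8, OH on C5', 2,2-dimethyl-2H-pyran fused at C3'–C4' (O on C4') | CC(C)=CCc1c(OCC=C)c2c(c3c(=O)c4c(oc13)oc1c3c(c(O)cc14)OC(C)(C)C=C3)OC(C)(C)CC2 | intermediate
26 | CNP0081330.0: as 25 with free 7-OH | CC(C)=CCc1c(O)c2c(c3c(=O)c4c(oc13)oc1c3c(c(O)cc14)OC(C)(C)C=C3)OC(C)(C)CC2 | target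

**Step count and risks**
Total: 13 steps. Longest linear sequence: 8 steps (15 to 26, steps 6–13); the ring-B branch (1 to 14, steps 1–5) joins at step 12.

Steps most likely to fail:

1. Step 12 (union). The conjugate addition of 23 to 14 may be slow, the hydroquinone adduct may exchange redox state with unreacted quinone, or the closure at C2 may lose the ring-A phenoxide instead of pyrrolidine. Fallback, setting out from 23 and 14 and coming back at 24 and then 25: the C3–C1' bond is made by Suzuki–Miyaura coupling instead of conjugate addition. 23 is iodinated at its enaminone carbon (NIS, MeCN, 0 °C) to 3-iodo-aminochromone F1. 14 takes up HBr (HBr in AcOH, CH2Cl2, 0 °C) in the same 1,4-sense to give bromohydroquinone F2, which is protected (MOMCl, iPr2NEt) as bis-MOM ether F3 and borylated (B2pin2, Pd(dppf)Cl2, KOAc, dioxane, 80 °C) to pinacol boronate F4. Coupling of F1 with F4 (Pd(dppf)Cl2, K3PO4, dioxane/H2O, 80 °C) gives protected biaryl F5; HCl in MeOH at 40 °C removes both MOM groups to give 24, which closes to 25 with loss of pyrrolidine.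

2. Step 4 (key step). The aryne may be consumed by ene reaction with the allylic methyl groups of 9 or by [4+2] addition across the enal instead of adding to the carbonyl oxygen, or the doubly ortho-substituted aryne may react too slowly with the weakly nucleophilic aldehyde. Fallback, setting out from 1 and coming back at 13: 1 is O-alkylated with 3-chloro-3-methylbut-1-yne (CuCl2·2H2O cat., DBU, MeCN, 0 °C) to aryl propargyl ether F6, which on heating in N,N-diethylaniline at 180 °C undergoes aromatic propargyl Claisen rearrangement to its only free ortho position, [1,5]-hydrogen shift and oxa-6π closure to 13.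

3. Step 10 (dihydropyran closure). The C8 prenyl cation may be captured (hydration, or ring closure onto O7 with loss of the allyl group), or the chelated 5-OH may attack too slowly. Fallback, setting out from 18 and coming back at 22: the ring is closed before the pyranone exists, when a non-chelated phenol is available. 18 with p-TsOH·H2O (5 mol %) in CH2Cl2 at 0 °C to rt, stopped at monocyclization, should give chromanyl ketone F7 (the two sides of 18 are equivalent, and the remaining hydroxyl is chelated and slower). KOtBu/CS2 then HCl converts F7 through its last free hydroxyl into thione F8, and MeI/K2CO3 gives 22.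

**Further compounds**
F1 | step 12 | 9-iodo-2,2-dimethyl-6-(3-methylbut-2-en-1-yl)-5-(prop-2-en-1-yloxy)-8-(pyrrolidin-1-yl)-3,4-dihydro-2H,10H-pyrano[2,3-f]chromen-10-one | O=c1c(I)c(N2CCCC2)oc2c(CC=C(C)C)c(OCC=C)c3CCC(C)(C)Oc3c12
F2 | step 12 | 6-bromo-2,2-dimethyl-2H-chromene-5,8-diol | Oc1cc(Br)c(O)c2C=CC(C)(C)Oc12
F3 | step 12 | 6-bromo-5,8-bis(methoxymethoxy)-2,2-dimethyl-2H-chromene | COCOc1cc(Br)c(OCOC)c2C=CC(C)(C)Oc12
F4 | step 12 | 2-[5,8-bis(methoxymethoxy)-2,2-dimethyl-2H-chromen-6-yl]-4,4,5,5-tetramethyl-1,3,2-dioxaborolane | COCOc1cc(B3OC(C)(C)C(C)(C)O3)c(OCOC)c2C=CC(C)(C)Oc12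
F5 | step 12 | 9-[5,8-bis(methoxymethoxy)-2,2-dimethyl-2H-chromen-6-yl] derivative of 23 | O=c1c(-c4cc(OCOC)c5OC(C)(C)C=Cc5c4OCOC)c(N4CCCC4)oc2c(CC=C(C)C)c(OCC=C)c3CCC(C)(C)Oc3c12
F6 | step 4 | 1,4-dimethoxy-2-[(2-methylbut-3-yn-2-yl)oxy]benzene | COc1ccc(OC)c(OC(C)(C)C#C)c1
F7 | step 10 | 1-[7-hydroxy-2,2-dimethyl-6-(3-methylbut-2-en-1-yl)-5-(prop-2-en-1-yloxy)-3,4-dihydro-2H-chromen-8-yl]ethan-1-one | CC(=O)c1c(O)c(CC=C(C)C)c(OCC=C)c2CCC(C)(C)Oc12
F8 | step 10 | 10-hydroxy-2,2-dimethyl-6-(3-methylbut-2-en-1-yl)-5-(prop-2-en-1-yloxy)-3,4-dihydro-2H,8H-pyrano[2,3-f]chromene-8-thione | S=c1cc(O)c2c3OC(C)(C)CCc3c(OCC=C)c(CC=C(C)C)c2o1
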